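**A leftover.** The zeta flask kept a leftover of starting material, averaging 13.5% from 3.00 h to 10.0 h. That leftover is the reading to watch, and I reckoned the flask at 50 h, which is the zeta flask carried on, from it.

| flask | starting material | protic impurity | remark | time |
|---|---|---|---|---|
| zeta | 1.5 M (fed, over 20 min) | 0.15 M | the very flask that is asked about, followed so far; the fed solution adds 1.0 times the starting volume |  |
| epsilon | 1 M (fed, over 20 min) | 0.15 M | run made earlier; the fed solution adds 1.0 times the starting volume |  |
| flask | 1.5 M (fed, over 20 min) | 0.150 M | the fed solution adds 1.0 times the starting volume | 50 h |

| run | time / h | starting material / % | target / % |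
|---|---|---|---|
| zeta | 0.500 | 14.0 | 42.3 |
| zeta | 1.50 | 12.0 | 39.4 |
| zeta | 3.00 | 13.4 | 38.8 |
| zeta | 4.00 | 12.1 | 38.4 |
| zeta | 6.00 | 14.4 | 38.6 |
| zeta | 8.00 | 13.3 | 39.4 |
| zeta | 10.0 | 14.2 | 39.1 |
| epsilon | 2.00 | 13.1 | 37.1 |
| epsilon | 5.00 | 11.9 | 36.2 |
| epsilon | 10.0 | 11.8 | 37.4 |
| epsilon | 15.0 | 12.6 | 36.7 |
| epsilon | 20.0 | 12.4 | 36.6 |
| epsilon | 30.0 | 13.5 | 36.0 |
| epsilon | 40.0 | 13.5 | 36.8 |

(standard deviation of a reading: 0.5 percentage points)

- every charge counts on the volume at the start, and the solution that is fed holds the whole dose
- the reaction counts as stopped when no species that holds the starting material changes by six tenths of a point or more over the second half of the time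

- the state of affairs at 50 h: stopped, and by what, or still going (it is still moving / forward and back rates have come level / all of the starting material has reacted)
- how much of the starting material has reacted by 50 h
- how much target there is at 50 h, in percent of the starting material charged
- how much isomer of the product there is at 50 h, in percent of the starting material charged

**The curve.** In the zeta flask the charge entered at a fraction 0.0500 min⁻¹ of itself, so the first knee lay at the end of the feed, 20 min. In the zeta flask target averaged 38.9% from 3.00 h to 10.0 h, but it read 42.3% at 0.500 h, which was 3.4 percentage points above that average and beyond the scatter. The second knee came by 1.50 h, when target read 39.4%, and 50 h is 33.3 such settling times. In the epsilon flask, starting material shifted by 0.4 points between 2.00 h and 40.0 h, inside the scatter. I therefore read the level as a balance (equilibrium).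

**Spread number.** In the epsilon flask target averaged 36.7% and starting material 12.7%. Target over starting material read 2.88 in the zeta flask and 2.89 in the epsilon flask. Different charges gave one ratio, so I took the balances as first order. I assumed that [protic impurity], the limiting reagent at 0.15 M against 1.5 M, removes its own amount of starting material. The spread number is then the fraction of the charge the impurity leaves, divided by the fraction standing as starting material: 6.68 in the zeta flask and 6.70 in the epsilon flask. I carried their average, 6.69.

**My reckoning.** For this flask the impurity takes 10.0%, so starting material stands at 13.5% and conversion at 86.5%. Target is 38.9%, and the unread isomer of the product, as the remainder, is 37.6%.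

**The forecast.** The forecast gave forward and back rates have come level, with 86.7% conversion, 39% target and 38% isomer of the product, holding that “Flat readings with starting material left mean the system has stopped at a balance”.

**The result.** The flask gave forward and back rates have come level, with 86.6% conversion, 39.0% target and 37.6% isomer of the product.

    starting material ⇌ isomer of the product (K = 2.80, k = 0.170 min⁻¹)
    starting material ⇌ target (K = 2.90, k = 0.460 min⁻¹)
    starting material + protic impurity → quenched substrate (k = 0.560 L mol⁻¹ min⁻¹)

**The reason.** The main reason for the leftover in this flask is the back reaction of target to starting material: the run without it converted 100%, against 86.6%. The flask's own conversion returns a spread number of 6.72.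

**Second flask.** With 0.60 M of protic impurity the share is 40.0%, so the spread number gives 8.97% starting material and 25.9% target. That flask held 8.96% and 26.0%.

(The runs were generated by integration for substances that don't exist, noise included.)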